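**Retrosynthetic overview**
- Feature: two identical hexasubstituted benzene rings joined by one sp3 CH2. In each ring the carbon substituents (bridging CH2 at C1, acetyl at C3, methyl at C5) alternate with oxygen (OH at C2, C4, C6). This C/O alternation is what a vinylketene plus ynol ether benzannulation produces, and the bridging CH2 maps onto C3 of a penta-1,4-diyne.
- Endgame disconnections: the two O-ethyl bonds (BBr3), the two O-silyl bonds (fluoride), and the two aryl–acetyl bonds (Friedel–Crafts at the single free CH of each ring).
- Key disconnection: both benzene rings at once, into one molecule of 1,5-bis(triisopropylsilyloxy)penta-1,4-diyne and two molecules of 3-ethoxy-2-methylcyclobut-2-en-1-one (four C–C bonds; the rings form one after the other in the same flask, and no ring exists before this step).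
- Precursors: the diyne from propargyl bromide and ethynylmagnesium bromide, then twofold acetylide oxygenation and O-silylation; the cyclobutenone from ketene and 1-ethoxypropyne.

Key step: step 4

Remark on the chemistry: penta-1,4-diyne cannot be freed from THF by distillation, so it is carried into step 2 as an assayed THF solution; base-washed glassware is assumed for steps 2 and 4 because silyl ynol ethers are acid-sensitive.

Step 1
Reactants: 1 propargyl bromide; 2 ethynylmagnesium bromide
Product: 3 penta-1,4-diyne
Conditions: 2 (1.3 equiv), CuCl (5 mol %), THF, 0 °C to rt; flash distillation, used as an assayed THF solution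
Reagents that add atoms: none
Why: Copper-catalysed coupling of an alkynyl Grignard reagent with a propargylic bromide (substitution at the CH2Br carbon) is the standard construction of a skipped 1,4-diyne, and the excess of 2 limits further propargylation of the product.

Step 2
Reactants: 3 penta-1,4-diyne
Product: 6 1,5-bis(triisopropylsilyloxy)penta-1,4-diyne, via 1,5-dilithiopenta-1,4-diyne 4 (not isolated), via dilithium penta-1,4-diyne-1,5-bis(olate) 5 (not isolated)
Conditions: n-BuLi (2.0 equiv, slow addition), THF, −78 °C; transfer into t-BuOOLi (2.2 equiv, from t-BuOOH and LiN(SiMe3)2, THF, −78 °C), −78 to 0 °C; i-Pr3SiOTf (2.4 equiv), −78 °C to rt; pentane/aq. NaHCO3, rapid filtration through Et3N-deactivated silica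
Reagents that add atoms: lithium tert-butyl peroxide, CC(C)(C)OO[Li]; triisopropylsilyl trifluoromethanesulfonate, CC(C)[Si](OS(=O)(=O)C(F)(F)F)(C(C)C)C(C)C
Why: Julia-type oxygenation of lithium acetylides: at −78 °C n-BuLi should remove the two acetylenic protons faster than the doubly propargylic ones, each acetylide attacks the peroxide oxygen of one molecule of t-BuOOLi to give the ynolate with loss of t-BuOLi, and the bulky silyl triflate silylates each ynolate on oxygen, not carbon.

Step 3
Reactants: 7 1-ethoxypropyne; 8 acetyl chloride
Product: 10 3-ethoxy-2-methylcyclobut-2-en-1-one, via ketene 9 (not isolated)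
Conditions: Et3N (1.3 equiv), MeCN, 8 added by syringe pump, 0 °C to rt; distillation
Reagents that add atoms: none
Why: Dehydrochlorination of 8 by Et3N releases ketene 9, which is trapped in a [2+2] cycloaddition by the electron-rich ynol ether 7, whose methyl-bearing nucleophilic carbon bonds to the ketene carbonyl carbon, so that methyl ends up at C2 and ethoxy at C3 of the cyclobutenone.

Step 4
Reactants: 6 1,5-bis(triisopropylsilyloxy)penta-1,4-diyne; 10 3-ethoxy-2-methylcyclobut-2-en-1-one
Product: 13 bis[4-ethoxy-6-hydroxy-3-methyl-2-(triisopropylsilyloxy)phenyl]methane, via 3-ethoxy-2-methylbuta-1,3-dien-1-one 11 (not isolated), via mono-annulated propargylphenol 12 (not isolated)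
Conditions: 10 (2.6 equiv in all, in two portions; two molecules are built into the product), degassed toluene (0.2 M), 110 °C, sealed tube, argon
Reagents that add atoms: 3-ethoxy-2-methylcyclobut-2-en-1-one (second molecule of 10, which builds the second ring), CCOC1=C(C)C(=O)C1
Why: Proposed new method: heating opens cyclobutenone 10 by 4π electrocyclic ring opening to vinylketene 11, whose ketene C=C adds in a [2+2] sense to one silyl ynol ether terminus of 6 (the alkyne carbon remote from oxygen bonding to the ketene carbonyl carbon), after which the cyclobutenone adduct reopens to a dienylketene that ring-closes and tautomerises to phenol 12, and the second alkyne then repeats the sequence with a second molecule of 10, so that one molecule of 6 and two of 10 add up to 13 with nothing split off. The closest known reaction type is the Danheiser benzannulation of a cyclobutenone with a single trialkylsiloxyalkyne; what is new is its twofold use on a skipped diyne whose two ynol ether termini share one doubly propargylic CH2, with a 3-alkoxycyclobutenone as the vinylketene source. Each benzene ring is closed by 6π electrocyclisation of the dienylketene, which joins the former ketene carbonyl carbon to the CH2 terminus of the ethoxyvinyl unit, so that the two lasting new bonds per ring are those of the [2+2] step and the ring order bridge CH2, OSi, CH3, OEt, CH, OH follows directly. No stereocentre is formed. The step needs regioselective [2+2] addition, which the oxygen-induced polarisation of the ynol ether should secure, and it needs the CH2 between the alkynes to resist propargyl–allenyl isomerisation and phenol 12 to resist addition to its own ynol ether or to 11, for which strictly neutral non-polar conditions, base-washed glass, the bulky silyl groups and the excess of 10 are relied on.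

Step 5
Reactants: 13 bis[4-ethoxy-6-hydroxy-3-methyl-2-(triisopropylsilyloxy)phenyl]methane; 8 acetyl chloride
Product: 14 bis[5-acetyl-4-ethoxy-6-hydroxy-3-methyl-2-(triisopropylsilyloxy)phenyl]methane
Conditions: TiCl4 (2.4 equiv), 8 (2.6 equiv in all; one acetyl group enters each ring), CH2Cl2, −40 to 0 °C; cold 1 M HCl work-up
Reagents that add atoms: acetyl chloride (second molecule of 8, which acylates the second ring), CC(Cl)=O
Why: TiCl4-mediated Friedel–Crafts ortho-acylation of a phenol: each ring has a single unsubstituted position, flanked by OH and OEt and para to the silyloxy group, and the chelated ortho-hydroxy ketone that results should deactivate the ring toward further electrophilic attack, including ipso attack at the methylene bridge.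

Step 6
Reactants: 14 bis[5-acetyl-4-ethoxy-6-hydroxy-3-methyl-2-(triisopropylsilyloxy)phenyl]methane
Product: 15 bis(3-acetyl-4-ethoxy-2,6-dihydroxy-5-methylphenyl)methane
Conditions: Bu4NF (2.5 equiv), AcOH (2.5 equiv), THF, 0 °C
Reagents that add atoms: none
Why: Fluoride-induced Si–O cleavage of aryl silyl ethers, driven by the strong Si–F bond, with acetic acid buffering so that the electron-rich phenoxides stay protonated while the aryl ethyl ethers and ketones are untouched.

Step 7
Reactants: 15 bis(3-acetyl-4-ethoxy-2,6-dihydroxy-5-methylphenyl)methane
Product: 16 bis(3-acetyl-2,4,6-trihydroxy-5-methylphenyl)methane (CNP0190887.0)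
Conditions: BBr3 (8 equiv), CH2Cl2, −78 to 0 °C; MeOH then water quench
Reagents that add atoms: none
Why: BBr3 dealkylation of aryl alkyl ethers (bromide attacks the O-ethyl carbon of the boron-coordinated ether), chosen over BCl3 because each acetyl oxygen is already held in a boron chelate by its free ortho-hydroxyl, so carbonyl-assisted cleavage of the second ortho-alkoxy group by the weaker Lewis acid cannot be counted on, while the acyl groups should protect the methylene bridge from protolytic scission.

**Compound list**
1 | propargyl bromide (3-bromoprop-1-yne) | BrCC#C | starting material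
2 | ethynylmagnesium bromide | C#C[Mg]Br | starting material
3 | penta-1,4-diyne | C#CCC#C | intermediate
4 | 1,5-dilithiopenta-1,4-diyne | [Li]C#CCC#C[Li] | intermediate
5 | dilithium penta-1,4-diyne-1,5-bis(olate) | [Li]OC#CCC#CO[Li] | intermediate
6 | 1,5-bis(triisopropylsilyloxy)penta-1,4-diyne | CC(C)[Si](C(C)C)(C(C)C)OC#CCC#CO[Si](C(C)C)(C(C)C)C(C)C | intermediate
7 | 1-ethoxypropyne | CCOC#CC | starting material
8 | acetyl chloride | CC(Cl)=O | starting material
9 | ketene | C=C=O | intermediate
10 | 3-ethoxy-2-methylcyclobut-2-en-1-one | CCOC1=C(C)C(=O)C1 | intermediate
11 | 3-ethoxy-2-methylbuta-1,3-dien-1-one (vinylketene) | CCOC(=C)C(C)=C=O | intermediate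
12 | 5-ethoxy-4-methyl-3-(triisopropylsilyloxy)-2-[3-(triisopropylsilyloxy)prop-2-yn-1-yl]phenol | CCOc1cc(O)c(CC#CO[Si](C(C)C)(C(C)C)C(C)C)c(O[Si](C(C)C)(C(C)C)C(C)C)c1C | intermediate
13 | bis[4-ethoxy-6-hydroxy-3-methyl-2-(triisopropylsilyloxy)phenyl]methane | CCOc1cc(O)c(Cc2c(O)cc(OCC)c(C)c2O[Si](C(C)C)(C(C)C)C(C)C)c(O[Si](C(C)C)(C(C)C)C(C)C)c1C | intermediate
14 | bis[5-acetyl-4-ethoxy-6-hydroxy-3-methyl-2-(triisopropylsilyloxy)phenyl]methane | CCOc1c(C(C)=O)c(O)c(Cc2c(O)c(C(C)=O)c(OCC)c(C)c2O[Si](C(C)C)(C(C)C)C(C)C)c(O[Si](C(C)C)(C(C)C)C(C)C)c1C | intermediate
15 | bis(3-acetyl-4-ethoxy-2,6-dihydroxy-5-methylphenyl)methane | CCOc1c(C(C)=O)c(O)c(Cc2c(O)c(C(C)=O)c(OCC)c(C)c2O)c(O)c1C | intermediate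
16 | bis(3-acetyl-2,4,6-trihydroxy-5-methylphenyl)methane | CC(=O)c1c(O)c(C)c(O)c(Cc2c(O)c(C)c(O)c(C(C)=O)c2O)c1O | target

Total step count: 7. Longest linear sequence: 6 steps (steps 1, 2, 4, 5, 6, 7); step 3 is the convergent branch.

**Steps most likely to fail**

First, step 4, the proposed new method. Three processes may defeat it:
- ring opening of the vinylogous-ester cyclobutenone that is too slow below the temperature at which the skipped diyne isomerises to an allenyl ynol ether;
- capture of the phenol of 12 by its own ynol ether or by ketene 11;
- a second annulation that stalls.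

The fallback uses only classical chemistry and does not build the rings. It sets out from acetyl chloride 8, which C-acetylates commercial 2-methylbenzene-1,3,5-triol F1 (AlCl3, nitrobenzene, rt to 60 °C; Friedel–Crafts acylation of a phloroglucinol) to give 1-(2,4,6-trihydroxy-3-methylphenyl)ethanone F2. The single free ring carbon of F2, flanked by two hydroxyls, is then condensed with formaldehyde (0.5 equiv, aqueous formalin, dilute aqueous KOH, 0 °C to rt; hydroxymethylation, then capture of the derived quinone methide by a second molecule). This should give 16 directly, so the fallback comes back to the route at the target 16.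

Second, step 2. The risks are prototropic isomerisation at the doubly propargylic CH2 under the strongly basic conditions, incomplete oxygen transfer to the second acetylide of the poorly soluble dianion 4, and silylation on carbon. The fallback replaces the one-flask twofold process through a dianion by two separate single oxygenations, each through a monoacetylide. It sets out from 3, used in threefold excess, with one equivalent of the weaker, bulkier base LiN(SiMe3)2 (THF, −78 °C), then t-BuOOLi and i-Pr3SiOTf. This should give triisopropyl(penta-1,4-diyn-1-yloxy)silane F3, which is isolated once the volatile excess of 3 is removed. A second pass of the same deprotonation, oxygenation and O-silylation on the remaining terminal alkyne of F3 returns to 6.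

Third, step 5. The risks are Lewis-acid-promoted scission of, or ipso-acylation at, the methylene bridge of the very electron-rich diarylmethane, O-acylation that does not go on to the ketone, and loss of the silyl ethers. The fallback moves the acetyl groups onto carbon without any Lewis acid. It sets out from 13, which is O-acetylated (Ac2O, pyridine, catalytic DMAP, CH2Cl2, rt) to bis[6-acetoxy-4-ethoxy-3-methyl-2-(triisopropylsilyloxy)phenyl]methane F4. Irradiation at 254 nm in degassed cyclohexane (photo-Fries rearrangement: homolysis of the aryl O–acyl bond and in-cage recombination) should deliver each acetyl group to the only open ortho position, the para position being blocked by methyl, and so return to 14.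

**Further compounds**
F1 | step 4 | 2-methylbenzene-1,3,5-triol (2-methylphloroglucinol) | Cc1c(O)cc(O)cc1O
F2 | step 4 | 1-(2,4,6-trihydroxy-3-methylphenyl)ethanone | CC(=O)c1c(O)cc(O)c(C)c1O
F3 | step 2 | triisopropyl(penta-1,4-diyn-1-yloxy)silane | C#CCC#CO[Si](C(C)C)(C(C)C)C(C)C
F4 | step 5 | bis[6-acetoxy-4-ethoxy-3-methyl-2-(triisopropylsilyloxy)phenyl]methane | CCOc1cc(OC(C)=O)c(Cc2c(OC(C)=O)cc(OCC)c(C)c2O[Si](C(C)C)(C(C)C)C(C)C)c(O[Si](C(C)C)(C(C)C)C(C)C)c1C
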